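**Plan**

1. Retrosynthetic cuts: the O4 silyl ether; the lactone bond O–C6 (key), which returns the lactone oxygen to a C12 tert-butyl ester and C6 to an ether bridge C6–O–C9; then C2=O (from C=CH2), C1–C2 (alkenylcerium + C1 ketone), the C5 ester, the C5–O bond (enol ether oxidation), the C12 oxidation level, the bridge bond O–C6, C5 itself (one-carbon ring enlargement) and the C9–O bond (epoxide), back to (R)-carvone.
2. Forward ring order: the six-membered ring is bought, enlarged to a cycloheptenone, bridged by O9 across C6/C9 to an 8-oxabicyclo[3.2.1]octan-3-one (temporary ring), and the γ-lactone is closed last, in the same event that opens the bridge. The C2–C4/C15 chain and the 2-methylbutanoate are attached on the bicycle.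
3. Enabling feature: on the seven-membered ring O6 (lactone) and O9 (hydroxyl) are 1,4 and trans, while O9 and O5 are cis. C9–O can therefore bridge to C6 on the β-face; in that bicycle the C7 acrylate is endo and lies directly behind the C6–O bond, so lactonisation is an intramolecular SN2 at C6 with the bridge oxygen as leaving group.
4. Stereochemistry: C7 from (R)-carvone; C9 by epoxidation anti to C7; C10 by equilibration in the bicycle; C5 and C1 by exo attack on the bicycle; C6 by inversion in the key step; C4 and C2' from (S)-pent-4-yn-2-ol and (S)-2-methylbutanoic acid.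

Key step: step 17

Remark on notation: atoms carry the target numbering throughout (ring C1, C5, C6, C7, C8, C9, C10; side chain C2–C4 and C15; C14 methyl on C10; C11–C13 acrylate/lactone carbons); α is the ring face that carries C11 on C7, β the opposite face.

Assumption: (S)-pent-4-yn-2-ol is taken as commercial (otherwise one step from (S)-propylene oxide and lithium acetylide).

**Route**

Step 1
Reactants: 1 (R)-(−)-carvone
Product: 2 trans-carvone oxide (9β,10β-epoxide anti to the 7α-isopropenyl group)
Conditions: 30% H2O2, NaOH (cat.), MeOH, 0 °C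
Reagents that add atoms: hydrogen peroxide, OO
Why: Weitz–Scheffer nucleophilic epoxidation of the enone, in which hydroperoxide adds to C9 anti to the C7 isopropenyl group, so that the new C9–O bond (and the transient C10–O bond) lies on the β-face.

Step 2
Reactants: 2 trans-carvone oxide
Product: 3 9β-hydroxy ketone (3-hydroxy-2-methyl-5-isopropenylcyclohexanone; hydroxyl trans to isopropenyl)
Conditions: SmI2, THF/MeOH, −90 °C
Reagents that add atoms: none
Why: Reductive opening of an α,β-epoxy ketone by single-electron transfer (ketyl formation, scission of the C10–O bond, protonation of the samarium enolate) should give the β-hydroxy ketone with C9 untouched; C10 forms as an epimer mixture (equatorial-methyl epimer drawn) that is corrected in step 5.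

Step 3
Reactants: 3 9β-hydroxy ketone
Product: 5 bis-silyl compound (9β-OTMS; C1=C6 trimethylsilyl enol ether), via 9β-trimethylsilyl ether 4 (not isolated)
Conditions: LDA (LiN(iPr)2, 2.3 equiv), TMSCl (4 equiv, in situ), THF, −78 °C
Reagents that add atoms: chlorotrimethylsilane, C[Si](C)(C)Cl
Why: The alkoxide is silylated first and LDA then removes the kinetically more accessible proton at the C6 methylene instead of the C10 methine, the enolate being trapped in situ as the less substituted silyl enol ether (kinetic enolate silylation) before retro-aldol or β-elimination can occur.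

Step 4
Reactants: 5 bis-silyl compound
Product: 6 siloxycyclopropane (1-trimethylsilyloxybicyclo[4.1.0]heptane; new methylene bridging C1 and C6)
Conditions: Et2Zn, CH2I2, CH2Cl2, 0 °C
Reagents that add atoms: diiodomethane, ICI
Why: Simmons–Smith cyclopropanation (diethylzinc variant) is much faster on the electron-rich silyl enol ether than on the 1,1-disubstituted isopropenyl alkene; the two new centres (methylene drawn anti to C7) are erased in step 5, so their configuration does not matter.

Step 5
Reactants: 6 siloxycyclopropane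
Product: 9 oxabicyclic ketone (6β,9β-oxygen bridge; C1 ketone; 10α-methyl; 7α-isopropenyl), via β-chloro ketone 7 (not isolated), via 9β-hydroxy enone 8 (not isolated)
Conditions: FeCl3, DMF, 0 °C; then NaOAc, MeOH, reflux; then DBU (cat.), CH2Cl2, rt
Reagents that add atoms: none
Why: Saegusa-type ring enlargement: FeCl3 oxidises the siloxycyclopropane, the internal C1–C6 bond breaks to the β-keto radical at C6 that is chlorinated, acetate then eliminates HCl and methanol removes the silyl ether, and the freed 9β-hydroxyl adds across the ring to C6 of the enone (transannular oxa-Michael addition, 5-exo-trig) necessarily on its own face, which sets C6 (β-oxygen), places the C7 substituent endo, and lets the base move the C10 methyl into the equatorial α-position anti to the oxygen bridge.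

Step 6
Reactants: 9 oxabicyclic ketone
Product: 10 allylic chloride (7α-(3-chloroprop-1-en-2-yl) oxabicyclic ketone)
Conditions: Ca(OCl)2, solid CO2, CH2Cl2/H2O, 0 °C
Reagents that add atoms: calcium hypochlorite, [Ca+2].[O-]Cl.[O-]Cl
Why: Ene-type allylic chlorination of the isopropenyl group by hypochlorous acid generated in situ is a standard reaction of carvone-type isopropenyl groups and leaves the ketone and the ether bridge alone.

Step 7
Reactants: 10 allylic chloride
Product: 11 enal (7α-(3-oxoprop-1-en-2-yl) oxabicyclic ketone)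
Conditions: N-methylmorpholine N-oxide, KI (cat.), NaHCO3, DMSO, 50 °C
Reagents that add atoms: N-methylmorpholine N-oxide, C[N+]1([O-])CCOCC1
Why: Amine N-oxide oxidation of an allylic halide (Kornblum-type): iodide-assisted SN2 substitution by the N-oxide oxygen and base-induced loss of N-methylmorpholine should give the 2-substituted acrolein.

Step 8
Reactants: 11 enal
Product: 12 acrylic acid (2-substituted prop-2-enoic acid on C7)
Conditions: NaClO2, NaH2PO4, 2-methyl-2-butene, t-BuOH/H2O, rt
Reagents that add atoms: sodium chlorite, [Na+].[O-]Cl=O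
Why: Pinnick oxidation converts the enal into the acrylic acid without touching the ketone, with 2-methyl-2-butene trapping the hypochlorous acid formed.

Step 9
Reactants: 12 acrylic acid
Product: 13 tert-butyl acrylate (oxabicyclic keto ester)
Conditions: tert-butyl 2,2,2-trichloroacetimidate, BF3·OEt2 (cat.), CH2Cl2/cyclohexane, rt
Reagents that add atoms: tert-butyl 2,2,2-trichloroacetimidate, CC(C)(C)OC(=N)C(Cl)(Cl)Cl
Why: Acid-catalysed O-alkylation of the carboxylic acid by the trichloroacetimidate gives the tert-butyl ester, chosen because it resists enolate and organocerium chemistry and is unmasked by the silyl triflate of step 17.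

Step 10
Reactants: 13 tert-butyl acrylate
Product: 14 triethylsilyl enol ether (C1(OTES)=C5)
Conditions: LDA (LiN(iPr)2), TESCl (in situ), THF, −78 °C
Reagents that add atoms: chlorotriethylsilane, CC[Si](Cl)(CC)CC
Why: Kinetic deprotonation occurs at the C5 methylene (exo, axial hydrogen) instead of the C10 methine and in situ O-silylation of the enolate prevents β-elimination of the bridge oxygen, while the hindered α-substituted acrylate is not attacked at −78 °C.

Step 11
Reactants: 14 triethylsilyl enol ether
Product: 16 5β-hydroxy ketone (axial hydroxyl next to the C1 ketone), via 5β-triethylsilyloxy ketone 15 (not isolated)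
Conditions: mCPBA, NaHCO3, CH2Cl2, −20 °C; then HF·pyridine, THF, 0 °C
Reagents that add atoms: 3-chloroperoxybenzoic acid, OOC(=O)c1cccc(Cl)c1
Why: Rubottom oxidation: the peracid epoxidises the silyl enol ether from the exo (β) face, the endo face being blocked by the C7–C8 bridge and its endo substituent, silyl migration gives the α-silyloxy ketone and fluoride frees the axial 5β-hydroxyl, which sets C5; the electron-poor acrylate does not react with the peracid.

Step 12
Reactants: 17 (S)-pent-4-yn-2-ol
Product: 18 (S)-tert-butyldimethyl(pent-4-yn-2-yloxy)silane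
Conditions: TBSCl, imidazole, DMF, rt
Reagents that add atoms: tert-butyldimethylsilyl chloride, CC(C)(C)[Si](C)(C)Cl
Why: Standard silylation of the secondary alcohol, which leaves the stereocentre untouched.

Step 13
Reactants: 18 (S)-tert-butyldimethyl(pent-4-yn-2-yloxy)silane
Product: 20 (S)-(4-bromopent-4-en-2-yloxy)(tert-butyl)dimethylsilane, via (Z)-2-bromoalkenyl-9-BBN 19 (not isolated)
Conditions: B-bromo-9-BBN, CH2Cl2, 0 °C; then AcOH, 0 °C to rt
Reagents that add atoms: B-bromo-9-borabicyclo[3.3.1]nonane, BrB1C2CCCC1CCC2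
Why: Bromoboration of the terminal alkyne adds boron to the terminal and bromine to the internal carbon (syn addition), and protodeboronation with acetic acid then gives the 2-bromo-1-alkene, the equivalent of the C2 acyl anion.

Step 14
Reactants: 20 (S)-(4-bromopent-4-en-2-yloxy)(tert-butyl)dimethylsilane, 16 5β-hydroxy ketone
Product: 23 1α,5β-diol carrying the 1β-[(4S)-4-silyloxypent-1-en-2-yl] group, via alkenyllithium 21 (not isolated), via alkenylcerium dichloride 22 (not isolated)
Conditions: t-BuLi (2 equiv per bromide), Et2O, −78 °C; CeCl3 (anhydrous), THF, −78 °C; then 16 (0.4 equiv), −78 to −30 °C; aq. NH4Cl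
Reagents that add atoms: none
Why: Bromine–lithium exchange and transmetalation give a weakly basic alkenylcerium reagent (organocerium 1,2-addition) that should add to the C1 ketone of the 5β-alkoxide from the exo (β) face, because the endo face is closed by the C7–C8 bridge and the endo C7 substituent, which sets C1 with the carbon chain β and the hydroxyl α; esters are not attacked by organocerium reagents.

Step 15
Reactants: 23 1α,5β-diol, 24 (S)-2-methylbutanoic acid
Product: 25 5β-[(S)-2-methylbutanoate] of the diol
Conditions: DCC, DMAP, CH2Cl2, 0 °C to rt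
Reagents that add atoms: none
Why: Steglich esterification acylates the only reactive hydroxyl, the secondary 5β-OH, since the C1 hydroxyl is tertiary and the C9 and C6 oxygens are still tied up in the ether bridge.

Step 16
Reactants: 25 5β-[(S)-2-methylbutanoate]
Product: 27 α-hydroxy ketone (C2 ketone; substrate of the key step), via ozonide 26 (not isolated)
Conditions: O3 (dosed to consumption of 25), CH2Cl2, −78 °C; then PPh3, −78 °C to rt
Reagents that add atoms: ozone, [O-][O+]=O
Why: Ozonolysis with reductive work-up cleaves the electron-rich 1,1-disubstituted alkene much faster than the electron-poor acrylate and unmasks the C2 ketone.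

Step 17
Reactants: 27 α-hydroxy ketone
Product: 30 4-O-TBS ether of the target (cis-fused α-methylene lactone; free 9β-OH), via silyl ester 28 (not isolated), via bis-silylated lactone 29 (not isolated)
Conditions: TMSOTf (3 equiv), 2,6-di-tert-butyl-4-methylpyridine (3.5 equiv), CH2Cl2, −78 to 0 °C; then MeOH, citric acid, 0 °C
Reagents that add atoms: none
Why: Proposed new method: TMSOTf first turns the tert-butyl ester into the silyl ester (isobutene is lost) and silylates the C1 hydroxyl, then silylates the bridging ether oxygen reversibly, and the carbonyl oxygen of the C12 silyl ester, which the endo C7 bond holds almost in line with the back of the C6–O bond, displaces the silyloxonium oxygen at C6 in an intramolecular SN2 reaction, after which loss of the silyl group from the dialkoxycarbenium ion gives the lactone and leaves the former bridge oxygen on C9 as its silyl ether. The closest known reaction types are the cleavage of cyclic ethers through silyloxonium ions by silyl iodides or triflates, the acid-induced opening of 7-oxabicyclo[2.2.1]heptanes with participation of a neighbouring acyl group, and the lactonisation of tert-butyl esters onto epoxides or iodonium ions. The only ring closed is the γ-lactone (O, C12, C11, C7, C6) by a 5-exo-tet closure, and it can only be cis-fused because the tether reaches C6 from the α-face alone. C6 is the one stereocentre that changes: it is inverted from 6β-O to 6α-O under control of the C7 stereocentre, while C9 keeps its configuration because its C–O bond is not broken. The step needs cleavage of the bridge at C6 and not at C9 and no ionisation at C1 or loss of the β-silyloxy group, which is secured because only C6 has a nucleophile behind its C–O bond, triflate is non-nucleophilic, the C1 oxygen is silylated and flanked by the C2 carbonyl, and the hindered pyridine removes triflic acid. Relief of the syn-axial strain between the 1α-oxygen and the endo C7 substituent of the bicycle adds driving force.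

Step 18
Reactants: 30 4-O-TBS ether of the target
Product: 31 CNP0291806.1 (target)
Conditions: HF·pyridine, pyridine, THF, 0 °C to rt
Reagents that add atoms: none
Why: Fluoride-mediated desilylation under buffered acidic conditions removes the silyl ether without retro-aldol cleavage or dehydration of the β-hydroxy ketone and leaves both esters and the methylene lactone intact.

**Compound list**

1 | (R)-(−)-carvone, (5R)-2-methyl-5-(prop-1-en-2-yl)cyclohex-2-en-1-one | C1[C@H](C(C)=C)CC=C(C)C1=O | starting material
2 | trans-carvone oxide, (1R,4R,6R)-1-methyl-4-(prop-1-en-2-yl)-7-oxabicyclo[4.1.0]heptan-2-one (9β,10β-epoxide) | C1[C@H](C(C)=C)C[C@H]2O[C@@]2(C)C1=O | intermediate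
3 | 9β-hydroxy ketone, 3-hydroxy-2-methyl-5-(prop-1-en-2-yl)cyclohexan-1-one, OH trans to isopropenyl (C10 epimers; equatorial-methyl epimer drawn) | C1[C@H](C(C)=C)C[C@@H](O)[C@@H](C)C1=O | intermediate
4 | 9β-trimethylsilyl ether of 3 | C1[C@H](C(C)=C)C[C@@H](O[Si](C)(C)C)[C@@H](C)C1=O | intermediate (not isolated)
5 | bis-silyl compound: 9β-OTMS, C1=C6 trimethylsilyl enol ether | C[Si](C)(C)OC1=C[C@H](C(C)=C)C[C@@H](O[Si](C)(C)C)[C@H]1C | intermediate
6 | siloxycyclopropane: 1-trimethylsilyloxybicyclo[4.1.0]heptane with 9β-OTMS, methylene bridging C1/C6 (β-methylene drawn) | C1[C@H]2[C@H](C(C)=C)C[C@@H](O[Si](C)(C)C)[C@@H](C)[C@@]12O[Si](C)(C)C | intermediate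
7 | β-chloro ketone: 6-chlorocycloheptan-1-one with 9β-OTMS, 10-methyl, 7α-isopropenyl (C6 epimers) | ClC1[C@H](C(C)=C)C[C@@H](O[Si](C)(C)C)[C@@H](C)C(=O)C1 | intermediate (not isolated)
8 | 9β-hydroxy enone: cyclohept-5-en-1-one (C5=C6) with 9β-OH, 10-methyl, 7α-isopropenyl | O=C1C=C[C@H](C(C)=C)C[C@@H](O)[C@H]1C | intermediate (not isolated)
9 | oxabicyclic ketone: 2-methyl-6-endo-(prop-1-en-2-yl)-8-oxabicyclo[3.2.1]octan-3-one, methyl equatorial (6β,9β-oxygen bridge, C1 ketone, 10α-methyl, 7α-isopropenyl) | O1[C@H]2[C@H](C(C)=C)C[C@@H]1[C@H](C)C(=O)C2 | intermediate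
10 | allylic chloride: 9 with 7α-(3-chloroprop-1-en-2-yl) | O1[C@H]2[C@H](C(CCl)=C)C[C@@H]1[C@H](C)C(=O)C2 | intermediate
11 | enal: 9 with 7α-(3-oxoprop-1-en-2-yl) | O1[C@H]2[C@H](C(C=O)=C)C[C@@H]1[C@H](C)C(=O)C2 | intermediate
12 | acrylic acid: 2-(oxabicyclic ketone-7α-yl)prop-2-enoic acid | O1[C@H]2[C@H](C(C(=O)O)=C)C[C@@H]1[C@H](C)C(=O)C2 | intermediate
13 | tert-butyl acrylate of 12 | O1[C@H]2[C@H](C(C(=O)OC(C)(C)C)=C)C[C@@H]1[C@H](C)C(=O)C2 | intermediate
14 | triethylsilyl enol ether C1(OTES)=C5 of 13 | O1[C@H]2[C@H](C(C(=O)OC(C)(C)C)=C)C[C@@H]1[C@H](C)C(O[Si](CC)(CC)CC)=C2 | intermediate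
15 | 5β-triethylsilyloxy ketone | O1[C@H]2[C@H](C(C(=O)OC(C)(C)C)=C)C[C@@H]1[C@H](C)C(=O)[C@H]2O[Si](CC)(CC)CC | intermediate (not isolated)
16 | 5β-hydroxy ketone (axial OH, syn to the oxygen bridge) | O1[C@H]2[C@H](C(C(=O)OC(C)(C)C)=C)C[C@@H]1[C@H](C)C(=O)[C@H]2O | intermediate
17 | (S)-pent-4-yn-2-ol | C#CC[C@H](C)O | starting material
18 | (S)-tert-butyldimethyl(pent-4-yn-2-yloxy)silane | C#CC[C@H](C)O[Si](C)(C)C(C)(C)C | intermediate
19 | (Z)-2-bromoalkenyl-9-BBN from 18 | Br/C(C[C@H](C)O[Si](C)(C)C(C)(C)C)=C\B1C2CCCC1CCC2 | intermediate (not isolated)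
20 | (S)-(4-bromopent-4-en-2-yloxy)(tert-butyl)dimethylsilane | C=C(Br)C[C@H](C)O[Si](C)(C)C(C)(C)C | intermediate
21 | alkenyllithium from 20 | [Li]C(=C)C[C@H](C)O[Si](C)(C)C(C)(C)C | intermediate (not isolated)
22 | alkenylcerium dichloride from 21 | Cl[Ce](Cl)C(=C)C[C@H](C)O[Si](C)(C)C(C)(C)C | intermediate (not isolated)
23 | 1α,5β-diol: oxabicycle with 1α-OH, 1β-[(4S)-4-(TBSO)pent-1-en-2-yl], 5β-OH, 10α-methyl, 7α-(tert-butyl acrylate) | O1[C@H]2[C@H](C(C(=O)OC(C)(C)C)=C)C[C@@H]1[C@H](C)[C@@](O)(C(=C)C[C@H](C)O[Si](C)(C)C(C)(C)C)[C@H]2O | intermediate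
24 | (S)-2-methylbutanoic acid | CC[C@H](C)C(=O)O | starting material
25 | 5β-[(S)-2-methylbutanoate] of 23 | O1[C@H]2[C@H](C(C(=O)OC(C)(C)C)=C)C[C@@H]1[C@H](C)[C@@](O)(C(=C)C[C@H](C)O[Si](C)(C)C(C)(C)C)[C@H]2OC(=O)[C@@H](C)CC | intermediate
26 | ozonide (1,2,4-trioxolane at C2, epimers) of 25 | O1[C@H]2[C@H](C(C(=O)OC(C)(C)C)=C)C[C@@H]1[C@H](C)[C@@](O)(C3(C[C@H](C)O[Si](C)(C)C(C)(C)C)OOCO3)[C@H]2OC(=O)[C@@H](C)CC | intermediate (not isolated)
27 | α-hydroxy ketone: oxabicycle with 1α-OH, 1β-[(3S)-3-(TBSO)butanoyl], 5β-(S)-2-methylbutanoate, 7α-(tert-butyl acrylate) | O1[C@H]2[C@H](C(C(=O)OC(C)(C)C)=C)C[C@@H]1[C@H](C)[C@@](O)(C(=O)C[C@H](C)O[Si](C)(C)C(C)(C)C)[C@H]2OC(=O)[C@@H](C)CC | intermediate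
28 | silyl ester: 27 with C12 trimethylsilyl ester and 1α-OTMS | O1[C@H]2[C@H](C(C(=O)O[Si](C)(C)C)=C)C[C@@H]1[C@H](C)[C@@](O[Si](C)(C)C)(C(=O)C[C@H](C)O[Si](C)(C)C(C)(C)C)[C@H]2OC(=O)[C@@H](C)CC | intermediate (not isolated)
29 | bis-silylated lactone: 1α-OTMS, 9β-OTMS, 4-OTBS derivative of the target | C=C1C(=O)O[C@@H]2[C@H]1C[C@@H](O[Si](C)(C)C)[C@H](C)[C@@](O[Si](C)(C)C)(C(=O)C[C@H](C)O[Si](C)(C)C(C)(C)C)[C@H]2OC(=O)[C@@H](C)CC | intermediate (not isolated)
30 | 4-O-TBS ether of the target | C=C1C(=O)O[C@@H]2[C@H]1C[C@@H](O)[C@H](C)[C@@](O)(C(=O)C[C@H](C)O[Si](C)(C)C(C)(C)C)[C@H]2OC(=O)[C@@H](C)CC | intermediate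
31 | CNP0291806.1: 6α,12-olide (cis-fused α-methylene-γ-lactone) with 9β-OH, 10α-methyl, 1α-OH, 1β-[(3S)-3-hydroxybutanoyl], 5β-[(S)-2-methylbutanoyloxy] | C=C1C(=O)O[C@@H]2[C@H]1C[C@@H](O)[C@H](C)[C@@](O)(C(=O)C[C@H](C)O)[C@H]2OC(=O)[C@@H](C)CC | target

**Step count and risks**

Total step count: 18. Longest linear sequence: 16 steps (steps 1–11 and 14–18 from 1); steps 12–13 make the side-chain fragment.

Steps most likely to fail:

1. Step 17 (Proposed new method). What may go wrong: the silyloxonium ion may not be opened at all, may be opened at C9 by an external nucleophile, or the strained tertiary α-ketol may ionise or undergo an acyloin shift before the lactone closes. Fallback with known chemistry, setting out from 13 and returning at 31: the kinetic enolate of 13 (LDA, then TBSOTf) gives the tert-butyldimethylsilyl enol ether F1. Catalytic TBSOTf in CH2Cl2 then induces the known retro-oxa-Michael opening of the bicyclic enol ether, with silyl transfer to the leaving oxygen, to the 9β-silyloxy cycloheptenone F2. t-BuOOH/DBU epoxidises the enone anti to the C7 substituent to the 5β,6β-epoxy ketone F3. TFA removes the tert-butyl group to the epoxy acid F4, which closes by the classical 5-exo opening of the epoxide at C6 (same O–C6 bond, inversion at C6, O5 left as the β-hydroxyl) to the hydroxy lactone F5. Steglich esterification with 24 gives the ester F6. Alkenylcerium 22 adds to the C1 ketone to give the tertiary alcohol F7; here facial control rests on the 10α-methyl group alone and must be checked. Ozonolysis through the ozonide F8 gives the bis-silyl ether F9, and HF·pyridine gives 31.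

2. Step 14. What may go wrong: addition to a ketone that is hindered on both faces may be slow, so that enolisation or proton transfer wins, and the adduct carries syn-axial strain between the new 1α-oxygen and the endo C7 group. Fallback, setting out from 16 and returning at 27: commercial (S)-but-3-yn-2-ol is silylated to (S)-(but-3-yn-2-yloxy)(tert-butyl)dimethylsilane F10. Its lithium acetylide (n-BuLi, then CeCl3), a much smaller nucleophile, adds to 16 from the exo face to the propargylic diol F11. Steglich esterification with 24 gives the ester F12. AgOAc/DBU under CO2 carboxylates the tertiary propargylic alcohol and closes it 5-exo-dig onto C2 to the α-alkylidene cyclic carbonate F13. Mild hydrolysis (water, DBU) releases CO2 and gives the C2 ketone 27.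

3. Step 5. What may go wrong: the oxidative ring opening may be incomplete or cleave the wrong cyclopropane bond, and dehydration of the β-hydroxy ketone may compete with the transannular addition. Fallback, setting out from 3 and returning at 9: 3 is protected as the triethylsilyl ether F14. TMSCHN2/BF3·OEt2 ring enlargement (migration of the less substituted C6) gives the α-trimethylsilyl cycloheptanone F15, which is protodesilylated on work-up to the cycloheptanone F16. LDA/TMSCl gives the kinetic trimethylsilyl enol ether F17 (towards C5). Saegusa–Ito dehydrogenation with Pd(OAc)2 gives the enone F18. TBAF removes the silyl ether, and the liberated alkoxide closes through 8 to 9.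

**Further compounds**

F1 | step 17 | tert-butyldimethylsilyl enol ether C1(OTBS)=C5 of 13 | O1[C@H]2[C@H](C(C(=O)OC(C)(C)C)=C)C[C@@H]1[C@H](C)C(O[Si](C)(C)C(C)(C)C)=C2
F2 | step 17 | 9β-silyloxy cycloheptenone (C1 ketone, C5=C6, 10α-methyl, 7α-tert-butyl acrylate) | O=C1C=C[C@H](C(C(=O)OC(C)(C)C)=C)C[C@@H](O[Si](C)(C)C(C)(C)C)[C@@H]1C
F3 | step 17 | 5β,6β-epoxy ketone | O=C1[C@H]2O[C@H]2[C@H](C(C(=O)OC(C)(C)C)=C)C[C@@H](O[Si](C)(C)C(C)(C)C)[C@@H]1C
F4 | step 17 | epoxy acid | O=C1[C@H]2O[C@H]2[C@H](C(C(=O)O)=C)C[C@@H](O[Si](C)(C)C(C)(C)C)[C@@H]1C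
F5 | step 17 | hydroxy lactone (6α,12-olide, 5β-OH, C1 ketone, 9β-OTBS) | C=C1C(=O)O[C@@H]2[C@H]1C[C@@H](O[Si](C)(C)C(C)(C)C)[C@H](C)C(=O)[C@H]2O
F6 | step 17 | 5β-(S)-2-methylbutanoate of F5 | C=C1C(=O)O[C@@H]2[C@H]1C[C@@H](O[Si](C)(C)C(C)(C)C)[C@H](C)C(=O)[C@H]2OC(=O)[C@@H](C)CC
F7 | step 17 | tertiary alcohol (1α-OH, 1β-alkenyl) from F6 | C=C1C(=O)O[C@@H]2[C@H]1C[C@@H](O[Si](C)(C)C(C)(C)C)[C@H](C)[C@@](O)(C(=C)C[C@H](C)O[Si](C)(C)C(C)(C)C)[C@H]2OC(=O)[C@@H](C)CC
F8 | step 17 | ozonide of F7 | C=C1C(=O)O[C@@H]2[C@H]1C[C@@H](O[Si](C)(C)C(C)(C)C)[C@H](C)[C@@](O)(C3(C[C@H](C)O[Si](C)(C)C(C)(C)C)OOCO3)[C@H]2OC(=O)[C@@H](C)CC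
F9 | step 17 | 4,9-bis-O-TBS ether of the target | C=C1C(=O)O[C@@H]2[C@H]1C[C@@H](O[Si](C)(C)C(C)(C)C)[C@H](C)[C@@](O)(C(=O)C[C@H](C)O[Si](C)(C)C(C)(C)C)[C@H]2OC(=O)[C@@H](C)CC
F10 | step 14 | (S)-(but-3-yn-2-yloxy)(tert-butyl)dimethylsilane | C#C[C@H](C)O[Si](C)(C)C(C)(C)C
F11 | step 14 | propargylic diol (1α-OH, 1β-alkynyl, 5β-OH) | O1[C@H]2[C@H](C(C(=O)OC(C)(C)C)=C)C[C@@H]1[C@H](C)[C@@](O)(C#C[C@H](C)O[Si](C)(C)C(C)(C)C)[C@H]2O
F12 | step 14 | 5β-(S)-2-methylbutanoate of F11 | O1[C@H]2[C@H](C(C(=O)OC(C)(C)C)=C)C[C@@H]1[C@H](C)[C@@](O)(C#C[C@H](C)O[Si](C)(C)C(C)(C)C)[C@H]2OC(=O)[C@@H](C)CC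
F13 | step 14 | (Z)-α-alkylidene cyclic carbonate spiro at C1 | O1[C@H]2[C@H](C(C(=O)OC(C)(C)C)=C)C[C@@H]1[C@H](C)[C@]3(OC(=O)O/C3=C\[C@H](C)O[Si](C)(C)C(C)(C)C)[C@H]2OC(=O)[C@@H](C)CC
F14 | step 5 | 9β-triethylsilyl ether of 3 | C1[C@H](C(C)=C)C[C@@H](O[Si](CC)(CC)CC)[C@@H](C)C1=O
F15 | step 5 | α-trimethylsilyl cycloheptanone (C5 epimers) | C1[C@H](C(C)=C)C[C@@H](O[Si](CC)(CC)CC)[C@@H](C)C(=O)C1[Si](C)(C)C
F16 | step 5 | ring-enlarged cycloheptanone (C1 ketone, C5 and C6 methylene, 9β-OTES) | C1[C@H](C(C)=C)C[C@@H](O[Si](CC)(CC)CC)[C@@H](C)C(=O)C1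
F17 | step 5 | trimethylsilyl enol ether C1(OTMS)=C5 of F16 | C1[C@H](C(C)=C)C[C@@H](O[Si](CC)(CC)CC)[C@@H](C)C(O[Si](C)(C)C)=C1
F18 | step 5 | 9β-triethylsilyloxy enone (C5=C6) | O=C1C=C[C@H](C(C)=C)C[C@@H](O[Si](CC)(CC)CC)[C@H]1C
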